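**Plan**

- Retrosynthesis: cut C2–phenyl (conjugate arylation of a chromone), then ring C at O1–C2, C2–C3 and C4–C4a (enaminone closure of an acetyl group placed on C4a), then ring A at C8a–C8, C7–C6 and C8a–C4a (vinylketene plus siloxyalkyne), then the methine–ring D bond (Michael addition of syncarpic acid to an enal).
- Feature used: ring A (C4a, C5, C6, C7, C8, C8a) is hexasubstituted with oxygens at C5, C7 and C8a. The annulation delivers them as ethyl ether, silyl ether and free phenol, with C4a the only unsubstituted carbon next to free O1, so acetyl transfer and ring C closure have one course only.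
- Forward order: ring D is bought; the methine is set on it; the aldehyde end becomes an alkyne and then a siloxyalkyne; ring A is formed by benzannulation with a diazo enone made in two steps; ring C is closed as a chromone; phenyl is added at C2; the three oxygen masks come off.
- Stereochemistry: the methine (S) comes from iminium catalysis with (R)-diphenylprolinol trimethylsilyl ether and is then locked because ring D is kept as an enol ether; C2 (R) comes from a ligand-controlled rhodium 1,4-addition of phenylboronic acid.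

Key step: step 8

Assumption: syncarpic acid is taken as a purchasable compound, and ring D of the target is handled as the enol tautomer drawn.
Shorthand: D-OMe = 2-methoxy-3,3,5,5-tetramethyl-4,6-dioxocyclohex-1-en-1-yl (ring D as methyl enol ether); D-OH = the same group with free 2-hydroxy; TIPS = triisopropylsilyl.

Step 1
Reactants: 1 ethyl vinyl ether; 2 N-methoxy-N-methylpropanamide
Product: 4 2-ethoxypent-1-en-3-one, via 1-ethoxyvinyllithium 3 (not isolated)
Conditions: t-BuLi, THF, −78 → 0 °C; then 2, −78 → 0 °C; aq. NH4Cl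
Reagents that add atoms: none
Why: Deprotonation of the vinyl ether at its oxygen-bearing carbon gives an acyl-anion equivalent, and its addition to the N-methoxy-N-methyl amide stops at the lithium-chelated tetrahedral adduct (Weinreb ketone synthesis), so a single vinyl group is delivered and the enone appears only on work-up.

Step 2
Reactants: 4 2-ethoxypent-1-en-3-one
Product: 6 4-diazo-2-ethoxypent-1-en-3-one, via trifluoroacetyl diketone 5 (not isolated)
Conditions: LiN(SiMe3)2, THF, −78 °C; CF3CO2CH2CF3; cold dilute aq. HCl wash; then MsN3, Et3N, H2O, MeCN, 20 °C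
Reagents that add atoms: methanesulfonyl azide, CS(=O)(=O)N=[N+]=[N-]
Why: Deacylative (Regitz-type) diazo transfer, in which the kinetic enolate at the only enolizable carbon is trifluoroacetylated and the activated diketone takes the diazo group from the sulfonyl azide with loss of the trifluoroacetyl group, is the standard way to alpha-diazo ketones of base-sensitive alkenyl ketones.

Step 3
Reactants: 7 3-methylbutanal
Product: 8 (2E)-5-methylhex-2-enal
Conditions: Ph3P=CHCHO, toluene, 80 °C
Reagents that add atoms: (triphenylphosphoranylidene)acetaldehyde, O=CC=P(c1ccccc1)(c1ccccc1)c1ccccc1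
Why: Wittig olefination with the stabilized formylmethylene ylide extends the aldehyde by two carbons and should give the E enal because the ylide is stabilized.

Step 4
Reactants: 9 syncarpic acid; 8 (2E)-5-methylhex-2-enal
Product: 10 (4S)-2-hydroxy-6,6,8,8-tetramethyl-4-(2-methylpropyl)-3,4-dihydro-2H-chromene-5,7(6H,8H)-dione (anomer mixture)
Conditions: (R)-α,α-diphenylprolinol trimethylsilyl ether (cat.), CH2Cl2, 20 °C
Reagents that add atoms: none
Why: Iminium-catalysed Michael addition of a cyclic 1,3-dicarbonyl carbon nucleophile to an enal: in the E iminium ion the diphenyl(silyloxy)methyl group of the (R)-catalyst covers one face of C3, so the enol carbon of 9 should add to the open face and set the methine as S, and closure to the lactol takes the adduct out of the retro-Michael equilibrium.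

Step 5
Reactants: 10 lactol (4S)
Product: 11 (3S)-3-(D-OMe)-5-methylhexanal
Conditions: Me3SiCHN2, MeOH/toluene, 0 → 20 °C
Reagents that add atoms: (trimethylsilyl)diazomethane, C[Si](C)(C)C=[N+]=[N-]
Why: O-Methylation of a vinylogous acid by a diazoalkane: the lactol is in ring-chain equilibrium with the acidic enol aldehyde, only that form protonates the reagent, either flanking oxygen gives the same compound because ring D is symmetric about its bond to the methine, and the enol ether both frees the aldehyde and blocks retro-Michael loss of ring D.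

Step 6
Reactants: 11 (3S)-3-(D-OMe)-5-methylhexanal
Product: 13 (3S)-3-(D-OMe)-5-methylhex-1-yne, via alkenyl nonaflate 12 (not isolated)
Conditions: C4F9SO2F, t-BuN=P(pyrrolidin-1-yl)3, DMF, −20 → 20 °C
Reagents that add atoms: none
Why: One-pot enol nonaflation and E2 elimination of an enolizable aldehyde to a terminal alkyne: the phosphazene base forms the aldehyde enolate, the sulfonyl fluoride traps it on oxygen and further base eliminates nonaflate, while ring D has no enolizable hydrogen and the methine C–H is not conjugated to a carbonyl group.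

Step 7
Reactants: 13 (3S)-3-(D-OMe)-5-methylhex-1-yne
Product: 16 (3S)-3-(D-OMe)-5-methyl-1-(TIPS-oxy)hex-1-yne, via lithium acetylide 14 (not isolated), via lithium ynolate 15 (not isolated)
Conditions: LiN(SiMe3)2, THF, −78 °C; t-BuOOLi (from t-BuOOH and LiN(SiMe3)2), −78 → 0 °C; i-Pr3SiOTf, −78 → 0 °C
Reagents that add atoms: tert-butyl hydroperoxide, CC(C)(C)OO; triisopropylsilyl trifluoromethanesulfonate, CC(C)[Si](OS(=O)(=O)C(F)(F)F)(C(C)C)C(C)C
Why: Oxidation of a lithium acetylide by lithium tert-butyl peroxide (oxygen transfer with loss of tert-butoxide) gives the ynolate, which the bulky silyl triflate traps on oxygen and not on carbon, and the amide base can neither add to nor enolize the fully substituted ring D.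

Step 8
Reactants: 6 4-diazo-2-ethoxypent-1-en-3-one; 16 (3S)-3-(D-OMe)-5-methyl-1-(TIPS-oxy)hex-1-yne
Product: 21 5-ethoxy-2-[(1S)-1-(D-OMe)-3-methylbutyl]-4-methyl-3-(TIPS-oxy)phenol, via vinylketene 17 (not isolated), via cyclobutenone 18 (not isolated), via dienylketene 19 (not isolated), via cyclohexadienone 20 (not isolated)
Conditions: 6 (1.5 equiv, slow addition), LEDs 420–450 nm, degassed toluene, 20 °C; then 80 °C in the dark
Reagents that add atoms: none
Why: Light absorbed only by the diazo enone expels nitrogen and the ethoxyvinyl group migrates (photo-Wolff rearrangement) to give vinylketene 17, which adds across the siloxyalkyne in a [2+2] cycloaddition to cyclobutenone 18, and thermal four-electron ring opening then gives dienylketene 19. The closest known reaction is the photochemical Danheiser benzannulation of diazo enones with siloxyalkynes. Ring A closes by thermal six-electron disrotatory electrocyclization of 19 (C8a to C4a), and the resulting cyclohexadienone 20 tautomerizes to the phenol. No stereocenter is created, the quaternary carbon of 18 disappears on ring opening, and the methine should stay S because no acid, base or ionizing reagent is present. The one selectivity needed is the regiochemistry of the [2+2] event, and the polarized siloxyalkyne supplies it: its carbon remote from oxygen bonds to the ketene carbonyl carbon (C8 to C8a) and its oxygen-bearing carbon to the methyl-bearing ketene carbon (C7 to C6), so the silyl ether ends at C7, the free hydroxyl at C8a and the ethoxy group at C5. Slow addition of 6 keeps the ketene concentration low so that the hindered phenol is not acylated, and the long wavelength leaves the enone chromophore of ring D unexcited.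

Step 9
Reactants: 21 5-ethoxy-2-[(1S)-1-(D-OMe)-3-methylbutyl]-4-methyl-3-(TIPS-oxy)phenol
Product: 22 5-ethoxy-2-[(1S)-1-(D-OMe)-3-methylbutyl]-4-methyl-3-(TIPS-oxy)phenyl acetate
Conditions: Ac2O, Et3N, DMAP (cat.), CH2Cl2, 0 → 20 °C
Reagents that add atoms: acetic anhydride, CC(=O)OC(C)=O
Why: Acylation of the only free phenol under nucleophilic catalysis places on O1 the acetyl group that will move to the neighbouring carbon, and it also removes a phenol that could otherwise add to the enol ether of ring D.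

Step 10
Reactants: 22 aryl acetate
Product: 23 1-{6-ethoxy-2-hydroxy-3-[(1S)-1-(D-OMe)-3-methylbutyl]-5-methyl-4-(TIPS-oxy)phenyl}ethan-1-one
Conditions: TiCl4, CH2Cl2, −20 → 20 °C; cold aq. NaHCO3
Reagents that add atoms: none
Why: Fries rearrangement: TiCl4 ionizes the aryl ester and the acylium ion attacks C4a, the only unsubstituted ring carbon, which is ortho to O1 and to the ethoxy group and para to the siloxy group, the product being held as the titanium chelate of the ortho-hydroxy ketone.

Step 11
Reactants: 23 ortho-hydroxy acetophenone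
Product: 25 5-ethoxy-8-[(1S)-1-(D-OMe)-3-methylbutyl]-6-methyl-7-(TIPS-oxy)-4H-chromen-4-one, via enaminone 24 (not isolated)
Conditions: Me2NCH(OMe)2, toluene, 90 °C; then camphorsulfonic acid, CH2Cl2, 20 °C
Reagents that add atoms: N,N-dimethylformamide dimethyl acetal, COC(OC)N(C)C
Why: Enaminone route to chromones: the acetyl group condenses with the amide acetal, and under acid the only hydroxyl ortho to the ketone (O1, since O5 is an ethyl ether) adds to the enaminone in a 6-endo oxa-Michael addition and dimethylamine is eliminated, which closes ring C.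

Step 12
Reactants: 25 chromone
Product: 26 (2R)-5-ethoxy-8-[(1S)-1-(D-OMe)-3-methylbutyl]-6-methyl-2-phenyl-7-(TIPS-oxy)-2,3-dihydro-4H-chromen-4-one
Conditions: PhB(OH)2, [Rh(OH)(cod)]2 (cat.), (R)-MeO-F12-BIPHEP [(R)-2,2'-bis{bis(3,4,5-trifluorophenyl)phosphino}-6,6'-dimethoxy-1,1'-biphenyl], CH2Cl2/H2O, 20 → 40 °C
Reagents that add atoms: phenylboronic acid, OB(O)c1ccccc1
Why: Rhodium-catalysed asymmetric 1,4-addition of an arylboronic acid to a chromone (Hayashi–Miyaura reaction): phenyl passes from boron to rhodium and is inserted at C2 on the face chosen by the chiral bisphosphine, the (R)-ligand being expected to give 2R by analogy with the sense known for cyclohexenone with biaryl bisphosphines, the base-free medium avoids ring opening, and the minor C2 epimer is a diastereomer that chromatography can remove.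

Step 13
Reactants: 26 protected flavanone
Product: 27 (2R)-5-hydroxy-8-[(1S)-1-(D-OH)-3-methylbutyl]-6-methyl-2-phenyl-7-(TIPS-oxy)-2,3-dihydro-4H-chromen-4-one
Conditions: BBr3, CH2Cl2, −78 → 0 °C; MeOH quench, aq. NaH2PO4
Reagents that add atoms: none
Why: Lewis-acid dealkylation with BBr3: boron binds the chelating C4 carbonyl/O5 pair and the vinylogous ester carbonyl of ring D, bromide removes ethyl and methyl by SN2 attack, the doubly flanked aryl silyl ether should persist at low temperature, and without base ring C does not open, so C2 and the methine are left alone.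

Step 14
Reactants: 27 silyl ether of the target
Product: 28 (2R)-5,7-dihydroxy-8-[(1S)-1-(D-OH)-3-methylbutyl]-6-methyl-2-phenyl-2,3-dihydro-4H-chromen-4-one (CNP0249552.1)
Conditions: Bu4NF, AcOH, THF, 0 → 20 °C; aq. NaH2PO4
Reagents that add atoms: none
Why: Fluoride cleavage of the aryl silyl ether, buffered with acetic acid so that no phenoxide opens ring C by retro-oxa-Michael reaction, frees O7 last, when ring D is already the unreactive free enol and cannot be attacked by the neighbouring phenol.

**Compound list**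

1 | ethyl vinyl ether | C=COCC | starting material
2 | N-methoxy-N-methylpropanamide | CCC(=O)N(C)OC | starting material
3 | 1-ethoxyvinyllithium | [Li]C(=C)OCC | intermediate
4 | 2-ethoxypent-1-en-3-one | CCC(=O)C(=C)OCC | intermediate
5 | 2-ethoxy-6,6,6-trifluoro-4-methylhex-1-ene-3,5-dione | C=C(OCC)C(=O)C(C)C(=O)C(F)(F)F | intermediate
6 | 4-diazo-2-ethoxypent-1-en-3-one | CC(=[N+]=[N-])C(=O)C(=C)OCC | intermediate
7 | 3-methylbutanal (isovaleraldehyde) | CC(C)CC=O | starting material
8 | (2E)-5-methylhex-2-enal | CC(C)C/C=C/C=O | intermediate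
9 | syncarpic acid (2,2,4,4-tetramethylcyclohexane-1,3,5-trione) | CC1(C)C(=O)CC(=O)C(C)(C)C1=O | starting material
10 | (4S)-2-hydroxy-6,6,8,8-tetramethyl-4-(2-methylpropyl)-3,4-dihydro-2H-chromene-5,7(6H,8H)-dione (anomer mixture) | OC1C[C@H](CC(C)C)C2=C(O1)C(C)(C)C(=O)C(C)(C)C2=O | intermediate
11 | (3S)-3-(D-OMe)-5-methylhexanal | O=CC[C@H](CC(C)C)C1=C(OC)C(C)(C)C(=O)C(C)(C)C1=O | intermediate
12 | (3S)-3-(D-OMe)-5-methylhex-1-en-1-yl nonafluorobutane-1-sulfonate (E/Z mixture) | O=S(=O)(OC=C[C@H](CC(C)C)C1=C(OC)C(C)(C)C(=O)C(C)(C)C1=O)C(F)(F)C(F)(F)C(F)(F)C(F)(F)F | intermediate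
13 | (3S)-3-(D-OMe)-5-methylhex-1-yne, systematic: 3-methoxy-4,4,6,6-tetramethyl-2-[(3S)-5-methylhex-1-yn-3-yl]cyclohex-2-ene-1,5-dione | C#C[C@H](CC(C)C)C1=C(OC)C(C)(C)C(=O)C(C)(C)C1=O | intermediate
14 | lithium acetylide of 13 | [Li]C#C[C@H](CC(C)C)C1=C(OC)C(C)(C)C(=O)C(C)(C)C1=O | intermediate
15 | lithium (3S)-3-(D-OMe)-5-methylhex-1-yn-1-olate | [Li]OC#C[C@H](CC(C)C)C1=C(OC)C(C)(C)C(=O)C(C)(C)C1=O | intermediate
16 | (3S)-3-(D-OMe)-5-methyl-1-(TIPS-oxy)hex-1-yne | CC(C)[Si](OC#C[C@H](CC(C)C)C1=C(OC)C(C)(C)C(=O)C(C)(C)C1=O)(C(C)C)C(C)C | intermediate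
17 | 3-ethoxy-2-methylbuta-1,3-dien-1-one | CCOC(=C)C(C)=C=O | intermediate
18 | 4-(1-ethoxyethenyl)-4-methyl-2-[1-(D-OMe)-3-methylbutyl]-3-(TIPS-oxy)cyclobut-2-en-1-one (methine as in 16; C4 epimers) | CCOC(=C)C1(C)C(=O)C([C@H](CC(C)C)C2=C(OC)C(C)(C)C(=O)C(C)(C)C2=O)=C1O[Si](C(C)C)(C(C)C)C(C)C | intermediate
19 | 5-ethoxy-4-methyl-2-[1-(D-OMe)-3-methylbutyl]-3-(TIPS-oxy)hexa-1,3,5-trien-1-one (methine as in 16; C2 and C5 cis across C3=C4) | CCOC(=C)/C(C)=C(O[Si](C(C)C)(C(C)C)C(C)C)\C([C@H](CC(C)C)C1=C(OC)C(C)(C)C(=O)C(C)(C)C1=O)=C=O | intermediate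
20 | 5-ethoxy-4-methyl-2-[1-(D-OMe)-3-methylbutyl]-3-(TIPS-oxy)cyclohexa-2,4-dien-1-one (methine as in 16) | CCOC1=C(C)C(O[Si](C(C)C)(C(C)C)C(C)C)=C([C@H](CC(C)C)C2=C(OC)C(C)(C)C(=O)C(C)(C)C2=O)C(=O)C1 | intermediate
21 | 5-ethoxy-2-[(1S)-1-(D-OMe)-3-methylbutyl]-4-methyl-3-(TIPS-oxy)phenol | CCOc1cc(O)c([C@H](CC(C)C)C2=C(OC)C(C)(C)C(=O)C(C)(C)C2=O)c(O[Si](C(C)C)(C(C)C)C(C)C)c1C | intermediate
22 | 5-ethoxy-2-[(1S)-1-(D-OMe)-3-methylbutyl]-4-methyl-3-(TIPS-oxy)phenyl acetate | CCOc1cc(OC(C)=O)c([C@H](CC(C)C)C2=C(OC)C(C)(C)C(=O)C(C)(C)C2=O)c(O[Si](C(C)C)(C(C)C)C(C)C)c1C | intermediate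
23 | 1-{6-ethoxy-2-hydroxy-3-[(1S)-1-(D-OMe)-3-methylbutyl]-5-methyl-4-(TIPS-oxy)phenyl}ethan-1-one | CCOc1c(C(C)=O)c(O)c([C@H](CC(C)C)C2=C(OC)C(C)(C)C(=O)C(C)(C)C2=O)c(O[Si](C(C)C)(C(C)C)C(C)C)c1C | intermediate
24 | (2E)-3-(dimethylamino)-1-{6-ethoxy-2-hydroxy-3-[(1S)-1-(D-OMe)-3-methylbutyl]-5-methyl-4-(TIPS-oxy)phenyl}prop-2-en-1-one | CCOc1c(C(=O)/C=C/N(C)C)c(O)c([C@H](CC(C)C)C2=C(OC)C(C)(C)C(=O)C(C)(C)C2=O)c(O[Si](C(C)C)(C(C)C)C(C)C)c1C | intermediate
25 | 5-ethoxy-8-[(1S)-1-(D-OMe)-3-methylbutyl]-6-methyl-7-(TIPS-oxy)-4H-chromen-4-one | CCOc1c(C)c(O[Si](C(C)C)(C(C)C)C(C)C)c([C@H](CC(C)C)C2=C(OC)C(C)(C)C(=O)C(C)(C)C2=O)c2occc(=O)c12 | intermediate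
26 | (2R)-5-ethoxy-8-[(1S)-1-(D-OMe)-3-methylbutyl]-6-methyl-2-phenyl-7-(TIPS-oxy)-2,3-dihydro-4H-chromen-4-one | CCOc1c(C)c(O[Si](C(C)C)(C(C)C)C(C)C)c([C@H](CC(C)C)C2=C(OC)C(C)(C)C(=O)C(C)(C)C2=O)c2O[C@@H](c3ccccc3)CC(=O)c12 | intermediate
27 | (2R)-5-hydroxy-8-[(1S)-1-(D-OH)-3-methylbutyl]-6-methyl-2-phenyl-7-(TIPS-oxy)-2,3-dihydro-4H-chromen-4-one | Cc1c(O)c2c(c([C@H](CC(C)C)C3=C(O)C(C)(C)C(=O)C(C)(C)C3=O)c1O[Si](C(C)C)(C(C)C)C(C)C)O[C@@H](c1ccccc1)CC2=O | intermediate
28 | (2R)-5,7-dihydroxy-8-[(1S)-1-(2-hydroxy-3,3,5,5-tetramethyl-4,6-dioxocyclohex-1-en-1-yl)-3-methylbutyl]-6-methyl-2-phenyl-2,3-dihydro-4H-chromen-4-one (CNP0249552.1) | Cc1c(O)c2c(c([C@H](CC(C)C)C3=C(O)C(C)(C)C(=O)C(C)(C)C3=O)c1O)O[C@@H](c1ccccc1)CC2=O | target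

**Step count**

Total: 14 steps. Longest linear sequence: 12 steps (steps 3 to 14, from 3-methylbutanal); the diazo enone branch (steps 1 and 2) joins at step 8.

**Steps most likely to fail**

Risk at step 8. After loss of nitrogen the methyl-substituted acyl carbene may shift a hydrogen instead of the alkenyl group, and the vinylketene may dimerize or acylate the product phenol while the hindered alkyne traps it slowly. The fallback generates the same vinylketene thermally, without a carbene, and sets out from siloxyalkyne 16. 1-Ethoxyprop-1-yne and dichloroketene (Cl3CCOCl, Zn, Et2O) give 4,4-dichloro-3-ethoxy-2-methylcyclobut-2-en-1-one F1, and Zn/AcOH removes both chlorines to give 3-ethoxy-2-methylcyclobut-2-en-1-one F2. Heating F2 with 16 in toluene (110–140 °C) opens the cyclobutenone to vinylketene 17, and the same cycloaddition, ring opening and electrocyclization return to the route at phenol 21.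

Risk at step 6. The strong base may move the new triple bond into an allene through the propargylic methine, which would erase the stereocenter, or elimination may stall at the alkenyl nonaflate of E geometry. The fallback brings the alkyne in as a nucleophile and obtains the single enantiomer by resolution; it sets out from syncarpic acid 9 and aldehyde 7. Knoevenagel condensation (piperidine cat., CH2Cl2) gives 2,2,4,4-tetramethyl-6-(3-methylbutylidene)cyclohexane-1,3,5-trione F3. Conjugate addition of HC≡CMgBr (THF, −78 → 0 °C) gives racemic 3-hydroxy-4,4,6,6-tetramethyl-2-(5-methylhex-1-yn-3-yl)cyclohex-2-ene-1,5-dione F4, and Me3SiCHN2 converts it into racemic 3-(D-OMe)-5-methylhex-1-yne F5. Preparative chromatography on a chiral stationary phase separates alkyne 13 from (3R)-3-(D-OMe)-5-methylhex-1-yne F6, and the route is rejoined at 13.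

Risk at step 10. The Lewis acid may cleave the silyl ether, or protonate or acylate C8 with loss of the side chain as a stabilized cation, before the acetyl group reaches C4a. The fallback introduces the carbonyl carbon under basic conditions and adds the methyl group afterwards; it sets out from phenol 21. Magnesium-mediated ortho-formylation (MgCl2, Et3N, paraformaldehyde, MeCN, reflux) gives 6-ethoxy-2-hydroxy-3-[(1S)-1-(D-OMe)-3-methylbutyl]-5-methyl-4-(TIPS-oxy)benzaldehyde F7. MeTi(Oi-Pr)3 (THF, −40 → 0 °C) adds to the aldehyde but not to the hindered ketones of ring D and gives 1-{6-ethoxy-2-hydroxy-3-[(1S)-1-(D-OMe)-3-methylbutyl]-5-methyl-4-(TIPS-oxy)phenyl}ethan-1-ol F8, and MnO2 (CH2Cl2) oxidizes F8 to ketone 23, where the route is rejoined.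

**Further compounds**

F1 | step 8 | 4,4-dichloro-3-ethoxy-2-methylcyclobut-2-en-1-one | CCOC1=C(C)C(=O)C1(Cl)Cl
F2 | step 8 | 3-ethoxy-2-methylcyclobut-2-en-1-one | CCOC1=C(C)C(=O)C1
F3 | step 6 | 2,2,4,4-tetramethyl-6-(3-methylbutylidene)cyclohexane-1,3,5-trione | CC(C)CC=C1C(=O)C(C)(C)C(=O)C(C)(C)C1=O
F4 | step 6 | racemic 3-hydroxy-4,4,6,6-tetramethyl-2-(5-methylhex-1-yn-3-yl)cyclohex-2-ene-1,5-dione | C#CC(CC(C)C)C1=C(O)C(C)(C)C(=O)C(C)(C)C1=O
F5 | step 6 | racemic 3-(D-OMe)-5-methylhex-1-yne | C#CC(CC(C)C)C1=C(OC)C(C)(C)C(=O)C(C)(C)C1=O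
F6 | step 6 | (3R)-3-(D-OMe)-5-methylhex-1-yne | C#C[C@@H](CC(C)C)C1=C(OC)C(C)(C)C(=O)C(C)(C)C1=O
F7 | step 10 | 6-ethoxy-2-hydroxy-3-[(1S)-1-(D-OMe)-3-methylbutyl]-5-methyl-4-(TIPS-oxy)benzaldehyde | CCOc1c(C=O)c(O)c([C@H](CC(C)C)C2=C(OC)C(C)(C)C(=O)C(C)(C)C2=O)c(O[Si](C(C)C)(C(C)C)C(C)C)c1C
F8 | step 10 | 1-{6-ethoxy-2-hydroxy-3-[(1S)-1-(D-OMe)-3-methylbutyl]-5-methyl-4-(TIPS-oxy)phenyl}ethan-1-ol (carbinol epimers) | CCOc1c(C(C)O)c(O)c([C@H](CC(C)C)C2=C(OC)C(C)(C)C(=O)C(C)(C)C2=O)c(O[Si](C(C)C)(C(C)C)C(C)C)c1C
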